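## Structural features

The target 31 is a 2-oxaspiro[4.5]deca-6,9-dien-8-one: a tetrahydrofuran (C1, O2, C3, C4, C5) joined through the quaternary spiro carbon C5 to a 7-methoxycyclohexa-2,5-dienone (C6=C7(OMe), C8=O, C9=C10). Four ring stereocentres stand in a row: C1 (side chain), C3 (4-hydroxy-3-methoxyphenyl), C4 (hydroxymethyl) and C5. A fifth, C1' on the chain, carries a hydroxymethyl group and the aryl ether of 4-(3-hydroxypropyl)-2-methoxyphenol. The C3 aryl and C4 hydroxymethyl groups are trans; the C4 hydroxymethyl group, C6 and the C1 side chain lie on one face, so the side chain is trans to the C3 aryl group across O2. C5 is stereogenic only because C6 leads to the methoxy-bearing C7 and C10 does not, so two nearly identical ring carbons must be told apart. The dienone is an ipso-dialkylated, dearomatised guaiacol: protonation at the C8 carbonyl lets C1 leave as an oxocarbenium ion with rearomatisation, so strong acid is excluded once the ring exists. The aryloxy group at C1' is β to C1 (E1cB from any C1 carbanion), and the free para-hydroxybenzylic ether at C3 is base-sensitive. The real difficulty is the C1–C5 bond to a quaternary centre with control of both C1 and C5; C5 is para to the C8 oxygen, and an ionic closure from a phenol ether would go ortho to an isochroman instead. The plan uses the fact that C7 and C8 are both at the carbonyl oxidation level: with C7 as ketone and C8 as dimethyl ketal, C5 becomes the β-carbon of the C5=C6–C7=O enone and can accept a nucleophilic radical at C1.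

## Logic of the disconnections

31 ⇒ 30. Four O–Si bonds are cut. The phenol para to C3 and the three primary alcohols stay masked through all basic, oxidative and radical steps. The forward step must use buffered fluoride, because acid fragments the dienone and free alkoxide could add to C6.

30 ⇒ 29 ⇒ 28. The C7–O–CH3 bond and the C8 carbonyl are cut. Methylating the C7 enolate first makes the C8 ketal doubly allylic, so it ionises at pH 4–5, far below the acidity that fragments 30; the free 7-hydroxy dienone is never formed. The forward step needs O- rather than C-methylation of a neopentyl-type enolate.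

28 ⇒ 27. The C10–H bond is traced to C10–Br. The bromine is a temporary control element and costs two steps. The forward step must reduce a vinyl bromide without touching the ketone.

27 ⇒ 26. The C1–C5 bond is cut (key step). This removes the spiro ring and two stereocentres and returns an acyclic α-alkoxy acid on a dearomatised arene. The forward step must add a C1 radical to C5 from one face and with one orientation of the side chain; the bromine at C10 is placed to enforce both.

26 ⇒ 25. One C8–OMe bond is cut, which rearomatises the ring to a 2-methoxyphenol. The phenol must be the only free one, and the product must not dimerise; the bromine para to the hydroxyl serves the second demand.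

25 ⇒ 24. Two O–allyl bonds (aryl ether and ester) are cut, so that one palladium step frees phenol and acid together. This avoids hydroxide, which the aryl silyl ether would not survive.

24 ⇒ 12 + 22. The O2–C1 ether bond is cut, dividing the molecule into a diaryl propanol and a four-carbon side chain. C1 becomes a planar radical later, so neither the leaving-group carbon of 22 nor the course of the substitution needs stereocontrol. The forward step needs substitution to outrun E1cB loss of aryloxide.

12 ⇒ 11 ⇒ 10 ⇒ 6 + 8. The C3–C4 bond is cut as an aldol. A trans relationship on the ring, with O2 and C5 as ring members, corresponds to the syn aldol, (2S,3S) at the imide stage. The forward step needs auxiliary control and fast reduction before C4 can epimerise.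

6 ⇒ 3 + 4; 3 ⇒ 2 ⇒ 1; 8 ⇒ 7. The N-acyl, O-allyl, C–Br and O–Si bonds are cut back to commercial materials. Bromination is placed first, where the free hydroxyl directs it para, to the future C10.

22 ⇒ 21 ⇒ 20 ⇒ 19 ⇒ 18. The C1 hydroxyl and the carboxyl carbon are traced to a vinyl group (dihydroxylation, oxidation of the primary alcohol, esterification, triflation). The vinyl group brings both carbons, and the new centre may form as either epimer.

18 ⇒ 17 + 15; 17 ⇒ 16; 15 ⇒ 14 ⇒ 13. The C1'–OAr bond is cut as an SN2 inversion of a secondary allylic alcohol, which fixes C1' from (S)-but-3-ene-1,2-diol. The forward step needs SN2 to beat SN2'.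

## Other disconnections considered

Alternative 1: The cut is at C6–C7 and C5–C10, building the six-membered ring by cycloaddition. In the forward sense the α-methylene lactone A2 and the diene A3 give the spirolactone silyl enol ether A1.
- In its favour: the reaction type is well established, C5 is made quaternary without dearomatisation, and the C4 substituent of A2 should steer the diene to the opposite face.
- Against it here: A1 carries C1 as a lactone carbonyl that must become a CH bearing the side chain, and an α-aryloxy carbanion cannot be added because it would eliminate. The ring still needs two dehydrogenations and a C7 oxygen placed on the correct side of C5.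
- Comparison: on mechanism it is the better plan, since nothing beyond known chemistry is needed. On structure it is no better, because C5 becomes defined only when C6 is distinguished from C10 after the cycloaddition. On step economy it is clearly worse, by an estimated eight or more steps after A1.

Alternative 2: The cut is at O2–C3 and C1–C5 in one operation. In the forward sense Sc(OTf)3 opens the spirocyclopropyl dienone A5, the aldehyde A6 adds through oxygen to C3, and the phenolate para carbon closes onto C1 to give the silylated target A4.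
- In its favour: it is the most convergent plan and delivers the protected target directly, without ketal, methylation or bromine steps. The phenolate para carbon is the only activated position next to the tether.
- Against it here: the closure is the microscopic reverse of the acid fragmentation of this class of dienone, so under a Lewis acid the open aromatic form may be preferred. C1 and C5 form with no control element, and A6 is an α-aryloxy aldehyde that epimerises easily.
- Comparison: on step economy it is the better plan. On structure (control of C1 and C5) and on mechanism (a Lewis acid acting on an acid-labile product) the chosen plan is stronger.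

Alternative 3: The cut is at the C7–O bond, with a temporary O–C6 bond from the C4 hydroxymethyl group. In the forward sense the alkoxide of the symmetric dienone A8 adds to C6 and the enolate is hydroxylated by an N-sulfonyloxaziridine to give the tricyclic ether A7.
- In its favour: C5 is not stereogenic in A8, and the tether can reach only the alkene cis to the hydroxymethyl group, so the C5 problem is solved by geometry. Both reaction types are known.
- Against it here: it does not make the spirocycle. A8 still needs a C1–C5 closure onto a para-substituted phenol, and A7 needs oxidation at C7, retro-oxa-Michael opening and methylation.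
- Comparison: on C5 control it is the equal of the bromine device of the chosen plan and better than an unsubstituted dienone. On mechanism it is safer for its own step. On step economy it is worse, and the hardest bond is left open.

Key step: step 18

Remarks on the chemistry:
- The trans arrangement of the C3 aryl and C4 hydroxymethyl groups requires the syn aldol, not the anti aldol; step 5 is therefore a syn aldol.
- C1 of the acid becomes a planar radical, so its configuration is left undefined in 19–26 (both epimers give the same radical).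
- A chair-like closure with the C1 side chain pseudo-equatorial would place it cis to the C3 aryl group, which is the C1 epimer of the target; the bromine at C10 is introduced to override this and to fix C5.
- Assumption: the C10 bromine and the triisopropylsilyl groups are treated as spectator and protecting groups; the bromine is removed in step 19.
- Abbreviations in names: TIPS = triisopropylsilyl; ArB = 5-allyloxy-2-bromo-4-methoxyphenyl; ArV = 3-methoxy-4-(TIPS-oxy)phenyl; ArG = 2-methoxy-4-[3-(TIPS-oxy)propyl]phenyl.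

Step 1
Reactants: 1 3-hydroxy-4-methoxyphenylacetic acid
Product: 2 2-bromo-5-hydroxy-4-methoxyphenylacetic acid
Conditions: Br2 (1.0 equiv), AcOH, 15 °C
Reagents that add atoms: bromine, BrBr
Why: Electrophilic aromatic bromination; the free hydroxyl directs para, to the carbon next to the side chain (the later C10), and one equivalent at low temperature should spare the hindered ortho position.

Step 2
Reactants: 2 2-bromo-5-hydroxy-4-methoxyphenylacetic acid
Product: 3 (5-allyloxy-2-bromo-4-methoxyphenyl)acetic acid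
Conditions: allyl bromide, NaOH (aq), EtOH, 60 °C; then HCl
Reagents that add atoms: allyl bromide, C=CCBr
Why: Williamson ether synthesis on the phenoxide; in aqueous base the carboxylate is a poor nucleophile and any allyl ester is saponified in the same pot.

Step 3
Reactants: 3 (5-allyloxy-2-bromo-4-methoxyphenyl)acetic acid; 4 (S)-4-benzyloxazolidin-2-one
Product: 6 (S)-4-benzyl-3-[(5-allyloxy-2-bromo-4-methoxyphenyl)acetyl]oxazolidin-2-one, via mixed pivalic anhydride 5 (not isolated)
Conditions: t-BuCOCl, Et3N, THF, −20 °C; then 4, LiCl, rt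
Reagents that add atoms: none
Why: N-acylation of the oxazolidinone through a mixed anhydride that is attacked at the less hindered arylacetyl carbonyl; no organolithium is used, so the aryl bromide is safe.

Step 4
Reactants: 7 vanillin
Product: 8 3-methoxy-4-(TIPS-oxy)benzaldehyde
Conditions: i-Pr3SiCl, imidazole, DMF, rt
Reagents that add atoms: triisopropylsilyl chloride, CC(C)[Si](Cl)(C(C)C)C(C)C
Why: Silylation of the phenol; the triisopropylsilyl aryl ether is chosen because it must survive the alkoxide of step 15 and the amide base of step 20.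

Step 5
Reactants: 6 (S)-4-benzyl-3-[(5-allyloxy-2-bromo-4-methoxyphenyl)acetyl]oxazolidin-2-one; 8 3-methoxy-4-(TIPS-oxy)benzaldehyde
Product: 10 (S)-4-benzyl-3-[(2S,3S)-2-ArB-3-hydroxy-3-ArV-propanoyl]oxazolidin-2-one, via boron Z-enolate 9 (not isolated)
Conditions: Bu2BOTf, i-Pr2NEt, CH2Cl2, −78 to 0 °C; 8, −78 to 0 °C; then pH 7 buffer, MeOH, H2O2, 0 °C
Reagents that add atoms: none
Why: Evans syn aldol through the Z boron enolate and a closed chair transition state; the benzyl group of the (S)-auxiliary shields one enolate face, which should set (2S,3S), the syn relationship that becomes trans at C3/C4 of the ring.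

Step 6
Reactants: 10 (S)-4-benzyl-3-[(2S,3S)-2-ArB-3-hydroxy-3-ArV-propanoyl]oxazolidin-2-one
Product: 11 (1S,2R)-2-ArB-1-ArV-propane-1,3-diol
Conditions: LiBH4, MeOH (1 equiv), THF, 0 °C
Reagents that add atoms: none
Why: Reductive cleavage of the imide to the primary alcohol; it is run cold and at once because the α-aryl β-hydroxy imide can epimerise at C4 or undergo retro-aldol cleavage, and the auxiliary is recovered.

Step 7
Reactants: 11 (1S,2R)-2-ArB-1-ArV-propane-1,3-diol
Product: 12 (1S,2R)-2-ArB-1-ArV-3-(TIPS-oxy)propan-1-ol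
Conditions: i-Pr3SiCl, imidazole, CH2Cl2, 0 °C to rt
Reagents that add atoms: triisopropylsilyl chloride, CC(C)[Si](Cl)(C(C)C)C(C)C
Why: Selective silylation of the primary hydroxyl, since the bulky chlorosilane should not reach the hindered benzylic alcohol; this silyl group is the one least prone to migrate to the neighbouring alkoxide in step 15.

Step 8
Reactants: 13 4-(3-hydroxypropyl)-2-methoxyphenol
Product: 15 2-methoxy-4-[3-(TIPS-oxy)propyl]phenol, via bis-silyl ether 14 (not isolated)
Conditions: i-Pr3SiCl (2.3 equiv), imidazole, DMF, rt; then Bu4NF (1.0 equiv), THF, −20 °C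
Reagents that add atoms: triisopropylsilyl chloride, CC(C)[Si](Cl)(C(C)C)C(C)C
Why: Exhaustive silylation followed by selective cleavage of the aryl silyl ether, which fluoride attacks far faster than the alkyl silyl ether because phenoxide is the better leaving group.

Step 9
Reactants: 16 (S)-but-3-ene-1,2-diol
Product: 17 (S)-1-(TIPS-oxy)but-3-en-2-ol
Conditions: i-Pr3SiCl, imidazole, CH2Cl2, 0 °C
Reagents that add atoms: triisopropylsilyl chloride, CC(C)[Si](Cl)(C(C)C)C(C)C
Why: Selective silylation of the primary hydroxyl of a 1,2-diol on steric grounds.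

Step 10
Reactants: 17 (S)-1-(TIPS-oxy)but-3-en-2-ol; 15 2-methoxy-4-[3-(TIPS-oxy)propyl]phenol
Product: 18 (R)-3-(ArG-oxy)-4-(TIPS-oxy)but-1-ene
Conditions: PPh3, i-PrO2CN=NCO2i-Pr, toluene, 0 °C to rt
Reagents that add atoms: none
Why: Mitsunobu etherification of the phenol with SN2 inversion at the allylic carbinol sets C1'; the SN2' by-product is achiral and linear, so it should be separable and cannot erode the configuration.

Step 11
Reactants: 18 (R)-3-(ArG-oxy)-4-(TIPS-oxy)but-1-ene
Product: 19 (2RS,3S)-3-(ArG-oxy)-4-(TIPS-oxy)butane-1,2-diol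
Conditions: OsO4 (2 mol%), N-methylmorpholine N-oxide, acetone/H2O, rt
Reagents that add atoms: N-methylmorpholine N-oxide, C[N+]1([O-])CCOCC1; water, O
Why: Catalytic syn dihydroxylation of the terminal alkene; the new centre (the later C1) may form as either epimer because it is erased in step 18.

Step 12
Reactants: 19 (2RS,3S)-3-(ArG-oxy)-4-(TIPS-oxy)butane-1,2-diol
Product: 20 (2RS,3S)-3-(ArG-oxy)-2-hydroxy-4-(TIPS-oxy)butanoic acid
Conditions: TEMPO (10 mol%), NaClO2, NaOCl (cat.), MeCN/phosphate buffer pH 6.8, rt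
Reagents that add atoms: sodium chlorite, [Na+].[O-]Cl=O
Why: Oxoammonium-catalysed oxidation selective for the primary alcohol, with chlorite taking the aldehyde on to the acid before glycol cleavage can occur; the secondary hydroxyl is oxidised much more slowly.

Step 13
Reactants: 20 (2RS,3S)-3-(ArG-oxy)-2-hydroxy-4-(TIPS-oxy)butanoic acid
Product: 21 allyl (2RS,3S)-3-(ArG-oxy)-2-hydroxy-4-(TIPS-oxy)butanoate
Conditions: allyl bromide, KHCO3, DMF, rt
Reagents that add atoms: allyl bromide, C=CCBr
Why: Carboxylate O-alkylation; the weak base leaves the α-hydroxyl untouched, and the allyl ester can later be removed without hydroxide.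

Step 14
Reactants: 21 allyl (2RS,3S)-3-(ArG-oxy)-2-hydroxy-4-(TIPS-oxy)butanoate
Product: 22 allyl (2RS,3S)-3-(ArG-oxy)-4-(TIPS-oxy)-2-(trifluoromethylsulfonyloxy)butanoate
Conditions: Tf2O, 2,6-lutidine, CH2Cl2, −78 °C; used crude
Reagents that add atoms: triflic anhydride, O=S(=O)(OS(=O)(=O)C(F)(F)F)C(F)(F)F
Why: Triflation of the α-hydroxy ester gives the most reactive α-carbonyl electrophile available, so that the ether can be formed at −78 °C.

Step 15
Reactants: 12 (1S,2R)-2-ArB-1-ArV-3-(TIPS-oxy)propan-1-ol; 22 allyl (2RS,3S)-3-(ArG-oxy)-4-(TIPS-oxy)-2-(trifluoromethylsulfonyloxy)butanoate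
Product: 24 allyl (2RS,3S)-2-[(1S,2R)-2-ArB-1-ArV-3-(TIPS-oxy)propoxy]-3-(ArG-oxy)-4-(TIPS-oxy)butanoate, via sodium alkoxide 23 (not isolated)
Conditions: NaN(SiMe3)2 (1.05 equiv), THF, −78 °C; then 22 (1.5 equiv), −78 to −20 °C
Reagents that add atoms: none
Why: Williamson etherification by SN2 displacement of the α-triflyloxy ester; the configuration at the attacked carbon is immaterial, C3 is untouched because its C–O bond is not broken, and the low temperature should hold back E1cB loss of aryloxide and silyl migration.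

Step 16
Reactants: 24 allyl (2RS,3S)-2-[(1S,2R)-2-ArB-1-ArV-3-(TIPS-oxy)propoxy]-3-(ArG-oxy)-4-(TIPS-oxy)butanoate
Product: 25 (2RS,3S)-2-[(1S,2R)-2-(2-bromo-5-hydroxy-4-methoxyphenyl)-1-ArV-3-(TIPS-oxy)propoxy]-3-(ArG-oxy)-4-(TIPS-oxy)butanoic acid
Conditions: Pd(PPh3)4 (5 mol%), morpholine, THF, rt; pH 5 buffer work-up
Reagents that add atoms: none
Why: Zerovalent-palladium π-allyl cleavage of the aryl allyl ether and the allyl ester in one operation, with morpholine as allyl acceptor; oxidative addition to the electron-rich aryl bromide should be too slow at room temperature to interfere.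

Step 17
Reactants: 25 (2RS,3S)-2-[(1S,2R)-2-(2-bromo-5-hydroxy-4-methoxyphenyl)-1-ArV-3-(TIPS-oxy)propoxy]-3-(ArG-oxy)-4-(TIPS-oxy)butanoic acid
Product: 26 (2RS,3S)-2-[(1S,2R)-2-(6-bromo-4,4-dimethoxy-3-oxocyclohexa-1,5-dien-1-yl)-1-ArV-3-(TIPS-oxy)propoxy]-3-(ArG-oxy)-4-(TIPS-oxy)butanoic acid
Conditions: PhI(OAc)2 (1.1 equiv), MeOH, 0 °C, 10 min; concentrated cold and used at once
Reagents that add atoms: methanol, CO
Why: Oxidative dearomatisation of the only free 2-methoxyphenol, with methanol adding at the methoxy-bearing carbon to give the masked ortho-benzoquinone; the bromine para to the former hydroxyl is expected to slow the Diels–Alder dimerisation typical of such dienones.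

Step 18
Reactants: 26 (2RS,3S)-2-[(1S,2R)-2-(6-bromo-4,4-dimethoxy-3-oxocyclohexa-1,5-dien-1-yl)-1-ArV-3-(TIPS-oxy)propoxy]-3-(ArG-oxy)-4-(TIPS-oxy)butanoic acid
Product: 27 (1S,3S,4R,5S)-10-bromo-8,8-dimethoxy-1-[(1S)-1-(ArG-oxy)-2-(TIPS-oxy)ethyl]-3-ArV-4-(TIPS-oxymethyl)-2-oxaspiro[4.5]dec-9-en-7-one
Conditions: [Ir(dF(CF3)ppy)2(dtbbpy)]PF6 (2 mol%), K2HPO4 (1 equiv), DMF (0.005 M), 450 nm LEDs, 20 °C, argon
Reagents that add atoms: none
Why: Proposed new method: the photoexcited trivalent-iridium complex oxidises the carboxylate of 26, loss of CO2 gives the nucleophilic α-alkoxy radical at C1 (both C1 epimers converge here), and this radical adds 5-exo-trig to C5, the β-carbon of the C5=C6–C7=O enone; the α-keto radical at C6 is then reduced by the divalent-iridium species and protonated, which closes a redox-neutral cycle. The closest known reaction type is the photoredox decarboxylative Giese addition of α-alkoxy acids to enones, and the closest known use of the acceptor is polar conjugate addition to masked ortho-benzoquinones. The tetrahydrofuran closes 5-exo because attack at C6 would be polarity-mismatched and attack at C9 would need a seven-membered ring. C5 is set by 1,3-allylic strain: the C10 bromine lies in the ring plane next to C4–H, so the radical, delivered from the C3 side, meets the face that leaves C6 cis to the C4 silyloxymethyl group. C1 is set by the same bromine: the side chain on the radical carbon should take the position above C6–H and not above C10–Br, which places it trans to the C3 aryl group, while the C3 and C4 substituents sit pseudo-equatorially in the chair-like transition state. The step needs selective oxidation of the carboxylate (the silyl aryl ethers are harder to oxidise), cyclisation faster than β-scission of the C1'–OAr bond, and no direct excitation of the dienone; high dilution, visible light and the dimerisation-resistant bromo dienone are chosen for these needs.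

Step 19
Reactants: 27 (1S,3S,4R,5S)-10-bromo-8,8-dimethoxy-1-[(1S)-1-(ArG-oxy)-2-(TIPS-oxy)ethyl]-3-ArV-4-(TIPS-oxymethyl)-2-oxaspiro[4.5]dec-9-en-7-one
Product: 28 (1S,3S,4R,5S)-8,8-dimethoxy-1-[(1S)-1-(ArG-oxy)-2-(TIPS-oxy)ethyl]-3-ArV-4-(TIPS-oxymethyl)-2-oxaspiro[4.5]dec-9-en-7-one
Conditions: Bu3SnH (3 equiv, 0.3 M), AIBN (cat.), toluene, 80 °C
Reagents that add atoms: none
Why: Radical chain hydrodebromination of the vinyl bromide; the high stannane concentration should trap the C10 vinyl radical before it can attack the nearby C3 aryl ring, and the isolated ketone and the ketal are inert to the stannyl radical.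

Step 20
Reactants: 28 (1S,3S,4R,5S)-8,8-dimethoxy-1-[(1S)-1-(ArG-oxy)-2-(TIPS-oxy)ethyl]-3-ArV-4-(TIPS-oxymethyl)-2-oxaspiro[4.5]dec-9-en-7-one
Product: 30 (1S,3S,4R,5S)-7-methoxy-1-[(1S)-1-(ArG-oxy)-2-(TIPS-oxy)ethyl]-3-ArV-4-(TIPS-oxymethyl)-2-oxaspiro[4.5]deca-6,9-dien-8-one, via trimethoxy diene 29 (not isolated)
Conditions: KN(SiMe3)2, THF/DMPU, −78 °C; Me2SO4, −78 to −20 °C; then citrate buffer pH 4.5, THF, 0 °C
Reagents that add atoms: dimethyl sulfate, COS(=O)(=O)OC; water, O
Why: The ketone can enolise only towards C6, and the potassium enolate, with C6 neopentyl-like next to the spiro centre, should be methylated on oxygen by the hard sulfate in a dipolar solvent. The ketal of 29 is then doubly allylic and should hydrolyse at pH 4–5, where the cation is captured by water much faster than it can lose C1, so neither strong acid nor the free 7-hydroxy dienone is involved.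

Step 21
Reactants: 30 (1S,3S,4R,5S)-7-methoxy-1-[(1S)-1-(ArG-oxy)-2-(TIPS-oxy)ethyl]-3-ArV-4-(TIPS-oxymethyl)-2-oxaspiro[4.5]deca-6,9-dien-8-one
Product: 31 (1S,3S,4R,5S)-1-{(1S)-2-hydroxy-1-[4-(3-hydroxypropyl)-2-methoxyphenoxy]ethyl}-3-(4-hydroxy-3-methoxyphenyl)-4-(hydroxymethyl)-7-methoxy-2-oxaspiro[4.5]deca-6,9-dien-8-one
Conditions: Bu4NF, AcOH (1:1), THF, 0 °C to rt
Reagents that add atoms: none
Why: Fluoride cleavage of the one aryl and three primary alkyl silyl ethers; the acetic acid buffer keeps the medium near neutral, so that no alkoxide adds to C6, no quinone methide forms at C3 and the dienone is not protonated.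

Compound list

1 | 3-hydroxy-4-methoxyphenylacetic acid | COc1ccc(CC(=O)O)cc1O | starting material
2 | 2-bromo-5-hydroxy-4-methoxyphenylacetic acid | COc1cc(Br)c(CC(=O)O)cc1O | intermediate
3 | (5-allyloxy-2-bromo-4-methoxyphenyl)acetic acid | COc1cc(Br)c(CC(=O)O)cc1OCC=C | intermediate
4 | (S)-4-benzyloxazolidin-2-one | O=C1OC[C@H](Cc2ccccc2)N1 | starting material
5 | mixed anhydride of 3 and pivalic acid | COc1cc(Br)c(CC(=O)OC(=O)C(C)(C)C)cc1OCC=C | intermediate (not isolated)
6 | (S)-4-benzyl-3-[(5-allyloxy-2-bromo-4-methoxyphenyl)acetyl]oxazolidin-2-one | COc1cc(Br)c(CC(=O)N2[C@@H](Cc3ccccc3)COC2=O)cc1OCC=C | intermediate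
7 | vanillin | COc1cc(C=O)ccc1O | starting material
8 | 3-methoxy-4-(TIPS-oxy)benzaldehyde | COc1cc(C=O)ccc1O[Si](C(C)C)(C(C)C)C(C)C | intermediate
9 | (Z)-dibutylboron enolate of 6 | CCCCB(CCCC)O/C(=C\c1cc(OCC=C)c(OC)cc1Br)N1[C@@H](Cc2ccccc2)COC1=O | intermediate (not isolated)
10 | (S)-4-benzyl-3-[(2S,3S)-2-ArB-3-hydroxy-3-ArV-propanoyl]oxazolidin-2-one | COc1cc(Br)c(cc1OCC=C)[C@H](C(=O)N1[C@@H](Cc2ccccc2)COC1=O)[C@@H](c1ccc(O[Si](C(C)C)(C(C)C)C(C)C)c(OC)c1)O | intermediate
11 | (1S,2R)-2-ArB-1-ArV-propane-1,3-diol | COc1cc(Br)c(cc1OCC=C)[C@H](CO)[C@@H](c1ccc(O[Si](C(C)C)(C(C)C)C(C)C)c(OC)c1)O | intermediate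
12 | (1S,2R)-2-ArB-1-ArV-3-(TIPS-oxy)propan-1-ol | COc1cc(Br)c(cc1OCC=C)[C@H](CO[Si](C(C)C)(C(C)C)C(C)C)[C@@H](c1ccc(O[Si](C(C)C)(C(C)C)C(C)C)c(OC)c1)O | intermediate
13 | 4-(3-hydroxypropyl)-2-methoxyphenol | COc1cc(CCCO)ccc1O | starting material
14 | 2-methoxy-1-(TIPS-oxy)-4-[3-(TIPS-oxy)propyl]benzene | COc1cc(CCCO[Si](C(C)C)(C(C)C)C(C)C)ccc1O[Si](C(C)C)(C(C)C)C(C)C | intermediate (not isolated)
15 | 2-methoxy-4-[3-(TIPS-oxy)propyl]phenol | COc1cc(CCCO[Si](C(C)C)(C(C)C)C(C)C)ccc1O | intermediate
16 | (S)-but-3-ene-1,2-diol | C=C[C@H](O)CO | starting material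
17 | (S)-1-(TIPS-oxy)but-3-en-2-ol | C=C[C@H](O)CO[Si](C(C)C)(C(C)C)C(C)C | intermediate
18 | (R)-3-(ArG-oxy)-4-(TIPS-oxy)but-1-ene | C=C[C@@H](Oc1ccc(CCCO[Si](C(C)C)(C(C)C)C(C)C)cc1OC)CO[Si](C(C)C)(C(C)C)C(C)C | intermediate
19 | (2RS,3S)-3-(ArG-oxy)-4-(TIPS-oxy)butane-1,2-diol (C2 epimer pair) | OCC(O)[C@H](CO[Si](C(C)C)(C(C)C)C(C)C)Oc1ccc(CCCO[Si](C(C)C)(C(C)C)C(C)C)cc1OC | intermediate
20 | (2RS,3S)-3-(ArG-oxy)-2-hydroxy-4-(TIPS-oxy)butanoic acid | OC(=O)C(O)[C@H](CO[Si](C(C)C)(C(C)C)C(C)C)Oc1ccc(CCCO[Si](C(C)C)(C(C)C)C(C)C)cc1OC | intermediate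
21 | allyl (2RS,3S)-3-(ArG-oxy)-2-hydroxy-4-(TIPS-oxy)butanoate | C=CCOC(=O)C(O)[C@H](CO[Si](C(C)C)(C(C)C)C(C)C)Oc1ccc(CCCO[Si](C(C)C)(C(C)C)C(C)C)cc1OC | intermediate
22 | allyl (2RS,3S)-3-(ArG-oxy)-4-(TIPS-oxy)-2-(trifluoromethylsulfonyloxy)butanoate | C=CCOC(=O)C(OS(=O)(=O)C(F)(F)F)[C@H](CO[Si](C(C)C)(C(C)C)C(C)C)Oc1ccc(CCCO[Si](C(C)C)(C(C)C)C(C)C)cc1OC | intermediate
23 | sodium alkoxide of 12 | COc1cc(Br)c(cc1OCC=C)[C@H](CO[Si](C(C)C)(C(C)C)C(C)C)[C@@H](c1ccc(O[Si](C(C)C)(C(C)C)C(C)C)c(OC)c1)[O-].[Na+] | intermediate (not isolated)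
24 | allyl (2RS,3S)-2-[(1S,2R)-2-ArB-1-ArV-3-(TIPS-oxy)propoxy]-3-(ArG-oxy)-4-(TIPS-oxy)butanoate | COc1cc(Br)c(cc1OCC=C)[C@H](CO[Si](C(C)C)(C(C)C)C(C)C)[C@@H](c1ccc(O[Si](C(C)C)(C(C)C)C(C)C)c(OC)c1)OC(C(=O)OCC=C)[C@H](CO[Si](C(C)C)(C(C)C)C(C)C)Oc1ccc(CCCO[Si](C(C)C)(C(C)C)C(C)C)cc1OC | intermediate
25 | (2RS,3S)-2-[(1S,2R)-2-(2-bromo-5-hydroxy-4-methoxyphenyl)-1-ArV-3-(TIPS-oxy)propoxy]-3-(ArG-oxy)-4-(TIPS-oxy)butanoic acid | COc1cc(Br)c(cc1O)[C@H](CO[Si](C(C)C)(C(C)C)C(C)C)[C@@H](c1ccc(O[Si](C(C)C)(C(C)C)C(C)C)c(OC)c1)OC(C(=O)O)[C@H](CO[Si](C(C)C)(C(C)C)C(C)C)Oc1ccc(CCCO[Si](C(C)C)(C(C)C)C(C)C)cc1OC | intermediate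
26 | (2RS,3S)-2-[(1S,2R)-2-(6-bromo-4,4-dimethoxy-3-oxocyclohexa-1,5-dien-1-yl)-1-ArV-3-(TIPS-oxy)propoxy]-3-(ArG-oxy)-4-(TIPS-oxy)butanoic acid (precursor of the key step) | COC1(OC)C=C(Br)C(=CC1=O)[C@H](CO[Si](C(C)C)(C(C)C)C(C)C)[C@@H](c1ccc(O[Si](C(C)C)(C(C)C)C(C)C)c(OC)c1)OC(C(=O)O)[C@H](CO[Si](C(C)C)(C(C)C)C(C)C)Oc1ccc(CCCO[Si](C(C)C)(C(C)C)C(C)C)cc1OC | intermediate
27 | (1S,3S,4R,5S)-10-bromo-8,8-dimethoxy-1-[(1S)-1-(ArG-oxy)-2-(TIPS-oxy)ethyl]-3-ArV-4-(TIPS-oxymethyl)-2-oxaspiro[4.5]dec-9-en-7-one (product of the key step) | COC1(OC)C(=O)C[C@]2(C(Br)=C1)[C@H](CO[Si](C(C)C)(C(C)C)C(C)C)[C@@H](c1ccc(O[Si](C(C)C)(C(C)C)C(C)C)c(OC)c1)O[C@@H]2[C@H](CO[Si](C(C)C)(C(C)C)C(C)C)Oc1ccc(CCCO[Si](C(C)C)(C(C)C)C(C)C)cc1OC | intermediate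
28 | (1S,3S,4R,5S)-8,8-dimethoxy-1-[(1S)-1-(ArG-oxy)-2-(TIPS-oxy)ethyl]-3-ArV-4-(TIPS-oxymethyl)-2-oxaspiro[4.5]dec-9-en-7-one | COC1(OC)C(=O)C[C@]2(C=C1)[C@H](CO[Si](C(C)C)(C(C)C)C(C)C)[C@@H](c1ccc(O[Si](C(C)C)(C(C)C)C(C)C)c(OC)c1)O[C@@H]2[C@H](CO[Si](C(C)C)(C(C)C)C(C)C)Oc1ccc(CCCO[Si](C(C)C)(C(C)C)C(C)C)cc1OC | intermediate
29 | (1S,3S,4R,5S)-7,8,8-trimethoxy-1-[(1S)-1-(ArG-oxy)-2-(TIPS-oxy)ethyl]-3-ArV-4-(TIPS-oxymethyl)-2-oxaspiro[4.5]deca-6,9-diene | COC1=C[C@]2(C=CC1(OC)OC)[C@H](CO[Si](C(C)C)(C(C)C)C(C)C)[C@@H](c1ccc(O[Si](C(C)C)(C(C)C)C(C)C)c(OC)c1)O[C@@H]2[C@H](CO[Si](C(C)C)(C(C)C)C(C)C)Oc1ccc(CCCO[Si](C(C)C)(C(C)C)C(C)C)cc1OC | intermediate (not isolated)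
30 | (1S,3S,4R,5S)-7-methoxy-1-[(1S)-1-(ArG-oxy)-2-(TIPS-oxy)ethyl]-3-ArV-4-(TIPS-oxymethyl)-2-oxaspiro[4.5]deca-6,9-dien-8-one | COC1=C[C@]2(C=CC1=O)[C@H](CO[Si](C(C)C)(C(C)C)C(C)C)[C@@H](c1ccc(O[Si](C(C)C)(C(C)C)C(C)C)c(OC)c1)O[C@@H]2[C@H](CO[Si](C(C)C)(C(C)C)C(C)C)Oc1ccc(CCCO[Si](C(C)C)(C(C)C)C(C)C)cc1OC | intermediate
31 | (1S,3S,4R,5S)-1-{(1S)-2-hydroxy-1-[4-(3-hydroxypropyl)-2-methoxyphenoxy]ethyl}-3-(4-hydroxy-3-methoxyphenyl)-4-(hydroxymethyl)-7-methoxy-2-oxaspiro[4.5]deca-6,9-dien-8-one | COC1=C[C@]2(C=CC1=O)[C@H](CO)[C@@H](c1ccc(O)c(OC)c1)O[C@@H]2[C@H](CO)Oc1ccc(CCCO)cc1OC | target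

Total step count: 21. Longest linear sequence: 13 steps (1 to 31 through steps 1–3, 5–7 and 15–21; the branch from 16 through steps 9–14 is equally long).

Steps least certain to work

Step 18 (key step). Three things are most likely to go wrong.
- The photochemistry may be diverted: the 2,4-dienone can be excited directly or by energy transfer and open to a ketene, or it can be reduced by the divalent-iridium species, instead of waiting for the C1 radical.
- The C1 radical may undergo β-scission of the C1'–OAr bond before it cyclises.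
- The side chain may take the intrinsically preferred pseudo-equatorial position, which would give the C1 epimer (side chain cis to the C3 aryl group), or C5 may form unselectively if the bromine fails to bias the C4–C5 rotamer.

The fallback uses the classical Barton reductive decarboxylation with radical cyclisation onto an enone, a thermal chain with no photocatalyst and no light. It sets out from 26, which is esterified in the dark with N-hydroxypyridine-2-thione (dicyclohexylcarbodiimide, CH2Cl2, 0 °C) to the thiohydroxamate ester F1. Heating F1 at 80 °C in toluene with tert-butyl thiol should release CO2, form the same C1 radical, close the ring and transfer hydrogen from the thiol to C6. The thiol does not reduce the vinyl bromide, so the control element stays in place, and the route is rejoined at 27.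

Step 15. Poor chemoselectivity of the hindered alkoxide is the likely failure: α-deprotonation of the triflate followed by loss of aryloxide (E1cB), or silyl transfer to the alkoxide, may outrun substitution at a β-branched secondary carbon. The fallback reverses the polarity and makes the O2–C3 bond instead.
- It sets out from 12, whose aryl silyl ether is cleaved selectively (Bu4NF, 1 equiv, THF, −40 °C) to the phenol F2.
- F2 is converted through its benzylic bromide (Me3SiBr, CH2Cl2; then aqueous NaHCO3) to the quinone methide F3.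
- Acid-catalysed conjugate addition of the hydroxy ester 21 to F3 gives the ether F4; both C3 epimers must be expected, and the wanted one is separated.
- Re-silylation of the phenol (i-Pr3SiCl, imidazole) rejoins the route at 24.

Step 20. Two processes threaten it: methylation at carbon (C6) instead of oxygen, and, if the hydrolysis is run too acidic, fragmentation of the C1–C5 bond with rearomatisation. The fallback separates enol ether formation from methylation.
- It sets out from 28, whose potassium enolate is trapped with Et3SiCl (a purely O-selective reaction) as the silyl enol ether F5.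
- The now doubly allylic ketal is hydrolysed at pH 5 to the silyloxy dienone F6.
- K2CO3 in methanol removes the enol silyl group to give the 7-hydroxy dienone F7.
- Me2SO4 and K2CO3 in acetone methylate F7, and the route is rejoined at 30.

Step 19. The C10 vinyl radical may be diverted before it is reduced: it can attack the C3 aryl ring, which lies on the same face, or abstract hydrogen within the molecule. The fallback is a two-electron hydrogenolysis with no radical: Pd(OAc)2, PPh3, formic acid and Et3N in DMF at 60 °C (oxidative addition of zerovalent palladium to the vinyl bromide, formate as hydride source). It sets out from 27, makes no new compound and rejoins the route at 28.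

Further compounds

F1 | step 18 | 2-thioxopyridin-1(2H)-yl ester of 26 (thiohydroxamate ester) | COC1(OC)C=C(Br)C(=CC1=O)[C@H](CO[Si](C(C)C)(C(C)C)C(C)C)[C@@H](c1ccc(O[Si](C(C)C)(C(C)C)C(C)C)c(OC)c1)OC(C(=O)On1ccccc1=S)[C@H](CO[Si](C(C)C)(C(C)C)C(C)C)Oc1ccc(CCCO[Si](C(C)C)(C(C)C)C(C)C)cc1OC
F2 | step 15 | (1S,2R)-2-ArB-1-(4-hydroxy-3-methoxyphenyl)-3-(TIPS-oxy)propan-1-ol | COc1cc(Br)c(cc1OCC=C)[C@H](CO[Si](C(C)C)(C(C)C)C(C)C)[C@@H](c1ccc(O)c(OC)c1)O
F3 | step 15 | 4-[(2R)-2-ArB-3-(TIPS-oxy)propylidene]-2-methoxycyclohexa-2,5-dien-1-one (quinone methide) | COC1=CC(=C[C@@H](CO[Si](C(C)C)(C(C)C)C(C)C)c2cc(OCC=C)c(OC)cc2Br)C=CC1=O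
F4 | step 15 | allyl (2RS,3S)-2-[(1S,2R)-2-ArB-1-(4-hydroxy-3-methoxyphenyl)-3-(TIPS-oxy)propoxy]-3-(ArG-oxy)-4-(TIPS-oxy)butanoate | COc1cc(Br)c(cc1OCC=C)[C@H](CO[Si](C(C)C)(C(C)C)C(C)C)[C@@H](c1ccc(O)c(OC)c1)OC(C(=O)OCC=C)[C@H](CO[Si](C(C)C)(C(C)C)C(C)C)Oc1ccc(CCCO[Si](C(C)C)(C(C)C)C(C)C)cc1OC
F5 | step 20 | (1S,3S,4R,5S)-8,8-dimethoxy-7-(triethylsilyloxy)-1-[(1S)-1-(ArG-oxy)-2-(TIPS-oxy)ethyl]-3-ArV-4-(TIPS-oxymethyl)-2-oxaspiro[4.5]deca-6,9-diene | CC[Si](CC)(CC)OC1=C[C@]2(C=CC1(OC)OC)[C@H](CO[Si](C(C)C)(C(C)C)C(C)C)[C@@H](c1ccc(O[Si](C(C)C)(C(C)C)C(C)C)c(OC)c1)O[C@@H]2[C@H](CO[Si](C(C)C)(C(C)C)C(C)C)Oc1ccc(CCCO[Si](C(C)C)(C(C)C)C(C)C)cc1OC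
F6 | step 20 | (1S,3S,4R,5S)-7-(triethylsilyloxy)-1-[(1S)-1-(ArG-oxy)-2-(TIPS-oxy)ethyl]-3-ArV-4-(TIPS-oxymethyl)-2-oxaspiro[4.5]deca-6,9-dien-8-one | CC[Si](CC)(CC)OC1=C[C@]2(C=CC1=O)[C@H](CO[Si](C(C)C)(C(C)C)C(C)C)[C@@H](c1ccc(O[Si](C(C)C)(C(C)C)C(C)C)c(OC)c1)O[C@@H]2[C@H](CO[Si](C(C)C)(C(C)C)C(C)C)Oc1ccc(CCCO[Si](C(C)C)(C(C)C)C(C)C)cc1OC
F7 | step 20 | (1S,3S,4R,5S)-7-hydroxy-1-[(1S)-1-(ArG-oxy)-2-(TIPS-oxy)ethyl]-3-ArV-4-(TIPS-oxymethyl)-2-oxaspiro[4.5]deca-6,9-dien-8-one | OC1=C[C@]2(C=CC1=O)[C@H](CO[Si](C(C)C)(C(C)C)C(C)C)[C@@H](c1ccc(O[Si](C(C)C)(C(C)C)C(C)C)c(OC)c1)O[C@@H]2[C@H](CO[Si](C(C)C)(C(C)C)C(C)C)Oc1ccc(CCCO[Si](C(C)C)(C(C)C)C(C)C)cc1OC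
F0 | step 19 | none | none
A1 | alternative 1 | spirolactone C8 trimethylsilyl enol ether (product of the cycloaddition) | C1C[C@]2(CC=C1O[Si](C)(C)C)[C@H](CO[Si](C)(C)C(C)(C)C)[C@@H](c1ccc(O[Si](C)(C)C(C)(C)C)c(OC)c1)OC2=O
A2 | alternative 1 | (4R,5S)-4-(tert-butyldimethylsilyloxymethyl)-5-[4-(tert-butyldimethylsilyloxy)-3-methoxyphenyl]-3-methylenedihydrofuran-2(3H)-one | C=C1[C@H](CO[Si](C)(C)C(C)(C)C)[C@@H](c2ccc(O[Si](C)(C)C(C)(C)C)c(OC)c2)OC1=O
A3 | alternative 1 | 2-(trimethylsilyloxy)buta-1,3-diene | C=CC(=C)O[Si](C)(C)C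
A4 | alternative 2 | tetrakis(tert-butyldimethylsilyl) ether of the target (product of the 3+2 step) | COC1=C[C@]2(C=CC1=O)[C@H](CO[Si](C)(C)C(C)(C)C)[C@@H](c1ccc(O[Si](C)(C)C(C)(C)C)c(OC)c1)O[C@@H]2[C@H](CO[Si](C)(C)C(C)(C)C)Oc1ccc(CCCO[Si](C)(C)C(C)(C)C)cc1OC
A5 | alternative 2 | 1-(tert-butyldimethylsilyloxymethyl)-2-[4-(tert-butyldimethylsilyloxy)-3-methoxyphenyl]-5-methoxyspiro[2.5]octa-4,7-dien-6-one (hydroxymethyl-bearing carbon configured as C4 of the target; the other two ring centres are erased on opening) | COC1=CC2(C=CC1=O)[C@H](CO[Si](C)(C)C(C)(C)C)C2c1ccc(O[Si](C)(C)C(C)(C)C)c(OC)c1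
A6 | alternative 2 | (S)-3-(tert-butyldimethylsilyloxy)-2-{2-methoxy-4-[3-(tert-butyldimethylsilyloxy)propyl]phenoxy}propanal | O=C[C@H](CO[Si](C)(C)C(C)(C)C)Oc1ccc(CCCO[Si](C)(C)C(C)(C)C)cc1OC
A7 | alternative 3 | tricyclic C6 ether with C7 hydroxyl (product of the oxa-Michael and hydroxylation step) | O=C1C=C[C@@]2([C@H](OC3)[C@H]1O)[C@H]3[C@@H](c1ccc(O[Si](C)(C)C(C)(C)C)c(OC)c1)O[C@@H]2[C@H](CO[Si](C)(C)C(C)(C)C)Oc1ccc(CCCO[Si](C)(C)C(C)(C)C)cc1OC
A8 | alternative 3 | 7-demethoxy spirodienone with free C4 hydroxymethyl group (symmetric dienone) | O=C1C=CC2(C=C1)[C@H](CO)[C@@H](c1ccc(O[Si](C)(C)C(C)(C)C)c(OC)c1)O[C@@H]2[C@H](CO[Si](C)(C)C(C)(C)C)Oc1ccc(CCCO[Si](C)(C)C(C)(C)C)cc1OC
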